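**Retrosynthetic overview**
- The acetate goes on last, by O-acylation of the free 15-alcohol 17 after desilylation; C15 is bought as (S)-oct-1-yn-3-ol.
- The only ring, the cyclopentenone, is closed late by ring-closing metathesis (C10=C11) between a C9 vinyl ketone and a C12 propenyl group, with loss of propene.
- Key disconnection C8–C12: Ireland–Claisen [3,3]-sigmatropic rearrangement of a (2S,3Z,5E)-dienyl ester of monomethyl azelate. The carbinol centre bought in (S)-but-3-yn-2-ol sets C8 and C12 and later leaves as propene.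
- The dienol comes from Sonogashira coupling of (S)-but-3-yn-2-ol with the (E)-vinyl iodide of O-silylated (S)-oct-1-yn-3-ol, then cis semi-reduction of the alkyne.

Assumption: prostaglandin numbering is used for positions (C1 = carboxyl carbon, C8/C12 = ring stereocentres, C15 = acetoxy carbon); the SMILES is read as (8R,12S,13E,15S).

**Route**

Step 1
Reactants: 1 (S)-oct-1-yn-3-ol
Product: 2 (S)-tert-butyldimethyl(oct-1-yn-3-yloxy)silane
Conditions: TBSCl, imidazole, DMF, 0 °C → rt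
Reagents that add atoms: tert-butyldimethylsilyl chloride, CC(C)(C)[Si](C)(C)Cl
Why: Imidazole-promoted silyl ether formation protects the C15 hydroxyl for the later enolate and Grignard steps and does not touch the C15 stereocentre.

Step 2
Reactants: 2 (S)-tert-butyldimethyl(oct-1-yn-3-yloxy)silane
Product: 4 (S,E)-tert-butyl[(1-iodooct-1-en-3-yl)oxy]dimethylsilane, via alkenylzirconocene chloride 3 (not isolated)
Conditions: Cp2Zr(H)Cl, THF, rt; then I2, 0 °C
Reagents that add atoms: iodine, II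
Why: Hydrozirconation is a syn, terminal-selective addition and iodinolysis of the C–Zr bond goes with retention, so only the (E)-1-iodoalkene forms.

Step 3
Reactants: 4 (S,E)-tert-butyl[(1-iodooct-1-en-3-yl)oxy]dimethylsilane; 5 (S)-but-3-yn-2-ol
Product: 6 (2S,5E,7S)-7-(tert-butyldimethylsilyloxy)dodec-5-en-3-yn-2-ol
Conditions: PdCl2(PPh3)2 (2 mol %), CuI (4 mol %), Et3N, THF, rt
Reagents that add atoms: none
Why: Sonogashira coupling joins the alkenyl iodide and the terminal alkyne with retention of the E geometry and tolerates the free propargylic alcohol; both stereocentres are spectators.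

Step 4
Reactants: 6 (2S,5E,7S)-7-(tert-butyldimethylsilyloxy)dodec-5-en-3-yn-2-ol
Product: 7 (2S,3Z,5E,7S)-7-(tert-butyldimethylsilyloxy)dodeca-3,5-dien-2-ol
Conditions: Zn dust activated with Cu(OAc)2 and AgNO3, MeOH/H2O (1:1), 45 °C
Reagents that add atoms: none
Why: Boland semi-reduction of a conjugated, hydroxyl-activated enyne adds two hydrogens cis and stops at the diene, giving the 3Z alkene next to the untouched 5E alkene.

Step 5
Reactants: 7 (2S,3Z,5E,7S)-7-(tert-butyldimethylsilyloxy)dodeca-3,5-dien-2-ol; 8 9-methoxy-9-oxononanoic acid (monomethyl azelate)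
Product: 9 (2S,3Z,5E,7S)-7-(tert-butyldimethylsilyloxy)dodeca-3,5-dien-2-yl methyl nonanedioate
Conditions: DCC, DMAP (cat.), CH2Cl2, 0 °C → rt
Reagents that add atoms: none
Why: Steglich esterification acylates the secondary dienylic alcohol under neutral conditions, so the ionisable carbinol keeps its configuration.

Step 6
Reactants: 9 (2S,3Z,5E,7S)-7-(tert-butyldimethylsilyloxy)dodeca-3,5-dien-2-yl methyl nonanedioate
Product: 12 (2R)-2-[(2E,4R,5E,7S)-7-(tert-butyldimethylsilyloxy)dodeca-2,5-dien-4-yl]-9-methoxy-9-oxononanoic acid, via bis(trimethylsilyl ketene acetal) 10 (not isolated), via trimethylsilyl ester 11 (not isolated)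
Conditions: LiN(iPr)2 (2.5 equiv), THF, −78 °C; Me3SiCl/Et3N; −78 °C → rt, then 60 °C; aq. citric acid work-up
Reagents that add atoms: none
Why: Ireland–Claisen [3,3]-sigmatropic rearrangement through a chair with the E(O)-ketene acetal (chain cis to the dienyl oxygen), the carbinol methyl equatorial and the Z-alkene substituent axial forms the C8–C12 bond suprafacially, relaying the (S)-carbinol centre to 8R and 12R (prostaglandin numbering) and giving an E-propenyl group, while the remote methyl ester is only transiently silylated.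

Step 7
Reactants: 12 (2R)-2-[(2E,4R,5E,7S)-7-(tert-butyldimethylsilyloxy)dodeca-2,5-dien-4-yl]-9-methoxy-9-oxononanoic acid
Product: 13 methyl (8R)-8-[(2E,4R,5E,7S)-7-(tert-butyldimethylsilyloxy)dodeca-2,5-dien-4-yl]-9-[methoxy(methyl)amino]-9-oxononanoate
Conditions: MeNH(OMe)·HCl, EDC·HCl, HOBt, iPr2NEt, CH2Cl2, 0 °C → rt
Reagents that add atoms: N,O-dimethylhydroxylamine hydrochloride, CNOC.Cl
Why: Carbodiimide/HOBt amide coupling turns the free C9 acid into the Weinreb amide under conditions too mild to epimerise C8.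

Step 8
Reactants: 13 methyl (8R)-8-[(2E,4R,5E,7S)-7-(tert-butyldimethylsilyloxy)dodeca-2,5-dien-4-yl]-9-[methoxy(methyl)amino]-9-oxononanoate
Product: 14 (8R)-8-[(2E,4R,5E,7S)-7-(tert-butyldimethylsilyloxy)dodeca-2,5-dien-4-yl]-9-[methoxy(methyl)amino]-9-oxononanoic acid
Conditions: LiOH·H2O, THF/H2O (3:1), 0 °C → rt; then 1 M HCl to pH 4
Reagents that add atoms: lithium hydroxide monohydrate, [Li+].[OH-].O
Why: Saponification cleaves the unhindered C1 methyl ester while the hindered tertiary amide and the silyl ether survive, so C1 is freed before any base-sensitive enone exists.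

Step 9
Reactants: 14 (8R)-8-[(2E,4R,5E,7S)-7-(tert-butyldimethylsilyloxy)dodeca-2,5-dien-4-yl]-9-[methoxy(methyl)amino]-9-oxononanoic acid
Product: 15 (8R)-8-[(2E,4R,5E,7S)-7-(tert-butyldimethylsilyloxy)dodeca-2,5-dien-4-yl]-9-oxoundec-10-enoic acid
Conditions: CH2=CHMgBr (3.5 equiv), THF, −78 → 0 °C; inverse quench into cold 1 M HCl
Reagents that add atoms: vinylmagnesium bromide, C=C[Mg]Br
Why: In this Weinreb ketone synthesis the first equivalent only deprotonates the acid (the carboxylate is inert) and the chelated tetrahedral adduct releases the vinyl ketone only on acidic quench, which prevents over-addition and amine conjugate addition.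

Step 10
Reactants: 15 (8R)-8-[(2E,4R,5E,7S)-7-(tert-butyldimethylsilyloxy)dodeca-2,5-dien-4-yl]-9-oxoundec-10-enoic acid
Product: 16 7-[(1R,2S)-2-[(1E,3S)-3-(tert-butyldimethylsilyloxy)oct-1-enyl]-5-oxocyclopent-3-en-1-yl]heptanoic acid
Conditions: second-generation Grubbs catalyst RuCl2(=CHPh)(PCy3)(H2IMes) (5 mol %), CH2Cl2 (0.005 M), 40 °C
Reagents that add atoms: none
Why: Ring-closing metathesis joins the vinyl ketone to the methyl-terminated propenyl alkene, which is favoured over the C13=C14 alkene shielded by the silyloxy/pentyl branch, and expels propene; C12 is untouched and C8 sits trans, its thermodynamic position α to the ketone.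

Step 11
Reactants: 16 7-[(1R,2S)-2-[(1E,3S)-3-(tert-butyldimethylsilyloxy)oct-1-enyl]-5-oxocyclopent-3-en-1-yl]heptanoic acid
Product: 17 7-[(1R,2S)-2-[(1E,3S)-3-hydroxyoct-1-enyl]-5-oxocyclopent-3-en-1-yl]heptanoic acid
Conditions: HF·pyridine, pyridine/THF, 0 °C → rt
Reagents that add atoms: none
Why: Buffered fluoride desilylation frees the allylic 15-hydroxyl without the strong base that would isomerise the enone towards the 8(12)-ene and without acid strong enough to ionise C15.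

Step 12
Reactants: 17 7-[(1R,2S)-2-[(1E,3S)-3-hydroxyoct-1-enyl]-5-oxocyclopent-3-en-1-yl]heptanoic acid
Product: 19 7-[(1R,2S)-2-[(1E,3S)-3-acetoxyoct-1-enyl]-5-oxocyclopent-3-en-1-yl]heptanoic acid, via mixed acetic anhydride 18 (not isolated)
Conditions: Ac2O (4 equiv), pyridine, DMAP (cat.), CH2Cl2, 0 °C → rt; then H2O/THF, rt
Reagents that add atoms: acetic anhydride, CC(=O)OC(C)=O
Why: DMAP-catalysed O-acylation acetylates the 15-hydroxyl with retention, and the mixed anhydride formed at C1 is hydrolysed back to the acid on stirring with water while the secondary acetate stays, giving the target.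

**Compound list**

1 | (S)-oct-1-yn-3-ol | CCCCC[C@H](O)C#C | starting material
2 | (S)-tert-butyldimethyl(oct-1-yn-3-yloxy)silane | CCCCC[C@H](O[Si](C)(C)C(C)(C)C)C#C | intermediate
3 | chloro[(1E,3S)-3-(tert-butyldimethylsilyloxy)oct-1-enyl]zirconocene (cyclopentadienyl rings drawn σ-bonded) | CCCCC[C@H](O[Si](C)(C)C(C)(C)C)/C=C/[Zr](Cl)(C1C=CC=C1)C1C=CC=C1 | intermediate (not isolated)
4 | (S,E)-tert-butyl[(1-iodooct-1-en-3-yl)oxy]dimethylsilane | CCCCC[C@H](O[Si](C)(C)C(C)(C)C)/C=C/I | intermediate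
5 | (S)-but-3-yn-2-ol | C[C@H](O)C#C | starting material
6 | (2S,5E,7S)-7-(tert-butyldimethylsilyloxy)dodec-5-en-3-yn-2-ol | C[C@H](O)C#C/C=C/[C@H](CCCCC)O[Si](C)(C)C(C)(C)C | intermediate
7 | (2S,3Z,5E,7S)-7-(tert-butyldimethylsilyloxy)dodeca-3,5-dien-2-ol | C[C@H](O)/C=C\C=C\[C@H](CCCCC)O[Si](C)(C)C(C)(C)C | intermediate
8 | 9-methoxy-9-oxononanoic acid (monomethyl azelate) | COC(=O)CCCCCCCC(=O)O | starting material
9 | (2S,3Z,5E,7S)-7-(tert-butyldimethylsilyloxy)dodeca-3,5-dien-2-yl methyl nonanedioate | C[C@H](OC(=O)CCCCCCCC(=O)OC)/C=C\C=C\[C@H](CCCCC)O[Si](C)(C)C(C)(C)C | intermediate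
10 | bis(trimethylsilyl ketene acetal) of 9, both ester ends as O-silyl ketene acetals with the chain cis to the alkoxy oxygen | C[C@H](O/C(O[Si](C)(C)C)=C\CCCCC/C=C(\OC)O[Si](C)(C)C)/C=C\C=C\[C@H](CCCCC)O[Si](C)(C)C(C)(C)C | intermediate (not isolated)
11 | trimethylsilyl (2R,8E)-2-[(2E,4R,5E,7S)-7-(tert-butyldimethylsilyloxy)dodeca-2,5-dien-4-yl]-9-methoxy-9-(trimethylsilyloxy)non-8-enoate | C[Si](C)(C)OC(=O)[C@H](CCCCC/C=C(\OC)O[Si](C)(C)C)[C@H](/C=C/C)/C=C/[C@H](CCCCC)O[Si](C)(C)C(C)(C)C | intermediate (not isolated)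
12 | (2R)-2-[(2E,4R,5E,7S)-7-(tert-butyldimethylsilyloxy)dodeca-2,5-dien-4-yl]-9-methoxy-9-oxononanoic acid | OC(=O)[C@H](CCCCCCC(=O)OC)[C@H](/C=C/C)/C=C/[C@H](CCCCC)O[Si](C)(C)C(C)(C)C | intermediate
13 | methyl (8R)-8-[(2E,4R,5E,7S)-7-(tert-butyldimethylsilyloxy)dodeca-2,5-dien-4-yl]-9-[methoxy(methyl)amino]-9-oxononanoate | CON(C)C(=O)[C@H](CCCCCCC(=O)OC)[C@H](/C=C/C)/C=C/[C@H](CCCCC)O[Si](C)(C)C(C)(C)C | intermediate
14 | (8R)-8-[(2E,4R,5E,7S)-7-(tert-butyldimethylsilyloxy)dodeca-2,5-dien-4-yl]-9-[methoxy(methyl)amino]-9-oxononanoic acid | CON(C)C(=O)[C@H](CCCCCCC(=O)O)[C@H](/C=C/C)/C=C/[C@H](CCCCC)O[Si](C)(C)C(C)(C)C | intermediate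
15 | (8R)-8-[(2E,4R,5E,7S)-7-(tert-butyldimethylsilyloxy)dodeca-2,5-dien-4-yl]-9-oxoundec-10-enoic acid | C=CC(=O)[C@H](CCCCCCC(=O)O)[C@H](/C=C/C)/C=C/[C@H](CCCCC)O[Si](C)(C)C(C)(C)C | intermediate
16 | 7-[(1R,2S)-2-[(1E,3S)-3-(tert-butyldimethylsilyloxy)oct-1-enyl]-5-oxocyclopent-3-en-1-yl]heptanoic acid | CCCCC[C@H](O[Si](C)(C)C(C)(C)C)/C=C/[C@H]1C=CC(=O)[C@@H]1CCCCCCC(=O)O | intermediate
17 | 7-[(1R,2S)-2-[(1E,3S)-3-hydroxyoct-1-enyl]-5-oxocyclopent-3-en-1-yl]heptanoic acid (the free 15-alcohol) | CCCCC[C@H](O)/C=C/[C@H]1C=CC(=O)[C@@H]1CCCCCCC(=O)O | intermediate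
18 | acetic 7-[(1R,2S)-2-[(1E,3S)-3-acetoxyoct-1-enyl]-5-oxocyclopent-3-en-1-yl]heptanoic anhydride | CCCCC[C@H](OC(C)=O)/C=C/[C@H]1C=CC(=O)[C@@H]1CCCCCCC(=O)OC(C)=O | intermediate (not isolated)
19 | 7-[(1R,2S)-2-[(1E,3S)-3-acetoxyoct-1-enyl]-5-oxocyclopent-3-en-1-yl]heptanoic acid | CCCCC[C@@H](/C=C/[C@H]1C=CC(=O)[C@@H]1CCCCCCC(=O)O)OC(C)=O | target

**Count and risks**

Total steps: 12. Longest linear sequence: 12 steps (1 → 19); 5 and 8 are bought and enter at steps 3 and 5.

Step 10 (ring-closing metathesis) is the most likely to fail. The catalyst could also engage the C13=C14 alkene, which would give a five-membered enone too and cut off the ω-chain, and the acryloyl end is a sluggish partner. The fallback sets out from 14 and comes back at 16. The Weinreb amide is reduced with iBu2AlH (2.2 equiv, THF, −78 °C; the carboxylate is not reduced) to the aldehyde (8R)-8-[(2E,4R,5E,7S)-7-(tert-butyldimethylsilyloxy)dodeca-2,5-dien-4-yl]-9-oxononanoic acid F1. CH2=CHMgBr then gives the allylic alcohol (8R)-8-[(2E,4R,5E,7S)-7-(tert-butyldimethylsilyloxy)dodeca-2,5-dien-4-yl]-9-hydroxyundec-10-enoic acid F2 as an inconsequential mixture of C9 epimers. Ring closure with the same second-generation Grubbs catalyst now starts at the reactive terminal vinyl carbinol and closes onto the unhindered propenyl group, giving the cyclopentenol 7-[2-[(1E,3S)-3-(tert-butyldimethylsilyloxy)oct-1-enyl]-5-hydroxycyclopent-3-en-1-yl]heptanoic acid F3 (ring centres as in 16). Dess–Martin periodinane (NaHCO3, CH2Cl2) oxidises it to 16.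

Step 6 (Ireland–Claisen) is the second risk. The Z-dienyl ketene acetal rearranges slowly because of the axial substituent in the chair, which leaves time for loss of the dienyl alkoxide, and enolate geometry limits the ratio at C8. The fallback sets out from 4 and comes back at 12 through the E,E series. Sonogashira coupling of 4 with bought (R)-but-3-yn-2-ol (C[C@@H](O)C#C) gives (2R,5E,7S)-7-(tert-butyldimethylsilyloxy)dodec-5-en-3-yn-2-ol F4. Hydroxyl-directed trans-reduction with NaAlH2(OCH2CH2OMe)2 (THF, 0 °C) gives (2R,3E,5E,7S)-7-(tert-butyldimethylsilyloxy)dodeca-3,5-dien-2-ol F5, which is esterified with 8 (DCC, DMAP) to (2R,3E,5E,7S)-7-(tert-butyldimethylsilyloxy)dodeca-3,5-dien-2-yl methyl nonanedioate F6. Enolisation with LiN(iPr)2 in THF/DMPU and Me3SiCl gives the bis(trimethylsilyl ketene acetal) with the chain cis to the silyloxy group F7 (from the Z(O)-enolate). With the E-alkene now equatorial, the (R)-carbinol and this enolate geometry lead to the same 8R,12R pair through the silyl ester trimethylsilyl (2R,8Z)-2-[(2E,4R,5E,7S)-7-(tert-butyldimethylsilyloxy)dodeca-2,5-dien-4-yl]-9-methoxy-9-(trimethylsilyloxy)non-8-enoate F8, and work-up gives 12. Any C8 epimer from the minor enolate converges later because C8 equilibrates to trans α to the ring ketone.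

Step 4 (semi-reduction) is the third risk: over-reduction, stalling, or Z to E drift of the conjugated diene. The fallback sets out from 2 and 5 and comes back at 7 by making the Z-alkene before the coupling. Compound 5 is iodinated (N-iodosuccinimide, AgNO3 cat., acetone) to (S)-4-iodobut-3-yn-2-ol F9 and reduced with diimide (2-nitrobenzenesulfonohydrazide, Et3N) to (S,Z)-4-iodobut-3-en-2-ol F10. Compound 2 is hydroborated with pinacolborane (Cp2Zr(H)Cl cat., 60 °C) to (S,E)-tert-butyldimethyl[[1-(4,4,5,5-tetramethyl-1,3,2-dioxaborolan-2-yl)oct-1-en-3-yl]oxy]silane F11. Suzuki coupling of F10 and F11 (Pd(PPh3)4, aq. K3PO4, THF, 50 °C) retains both alkene geometries and gives 7.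

**Further compounds**

F1 | step 10 | (8R)-8-[(2E,4R,5E,7S)-7-(tert-butyldimethylsilyloxy)dodeca-2,5-dien-4-yl]-9-oxononanoic acid | O=C[C@H](CCCCCCC(=O)O)[C@H](/C=C/C)/C=C/[C@H](CCCCC)O[Si](C)(C)C(C)(C)C
F2 | step 10 | (8R)-8-[(2E,4R,5E,7S)-7-(tert-butyldimethylsilyloxy)dodeca-2,5-dien-4-yl]-9-hydroxyundec-10-enoic acid (C9 epimers) | C=CC(O)[C@H](CCCCCCC(=O)O)[C@H](/C=C/C)/C=C/[C@H](CCCCC)O[Si](C)(C)C(C)(C)C
F3 | step 10 | 7-[2-[(1E,3S)-3-(tert-butyldimethylsilyloxy)oct-1-enyl]-5-hydroxycyclopent-3-en-1-yl]heptanoic acid (ring centres as in 16, carbinol epimers) | CCCCC[C@H](O[Si](C)(C)C(C)(C)C)/C=C/[C@H]1C=CC(O)[C@@H]1CCCCCCC(=O)O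
F4 | step 6 | (2R,5E,7S)-7-(tert-butyldimethylsilyloxy)dodec-5-en-3-yn-2-ol | C[C@@H](O)C#C/C=C/[C@H](CCCCC)O[Si](C)(C)C(C)(C)C
F5 | step 6 | (2R,3E,5E,7S)-7-(tert-butyldimethylsilyloxy)dodeca-3,5-dien-2-ol | C[C@@H](O)/C=C/C=C/[C@H](CCCCC)O[Si](C)(C)C(C)(C)C
F6 | step 6 | (2R,3E,5E,7S)-7-(tert-butyldimethylsilyloxy)dodeca-3,5-dien-2-yl methyl nonanedioate | C[C@@H](OC(=O)CCCCCCCC(=O)OC)/C=C/C=C/[C@H](CCCCC)O[Si](C)(C)C(C)(C)C
F7 | step 6 | bis(trimethylsilyl ketene acetal) of F6 with the chain cis to the silyloxy group at both ends | C[C@@H](O/C(O[Si](C)(C)C)=C/CCCCC/C=C(/OC)O[Si](C)(C)C)/C=C/C=C/[C@H](CCCCC)O[Si](C)(C)C(C)(C)C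
F8 | step 6 | trimethylsilyl (2R,8Z)-2-[(2E,4R,5E,7S)-7-(tert-butyldimethylsilyloxy)dodeca-2,5-dien-4-yl]-9-methoxy-9-(trimethylsilyloxy)non-8-enoate | C[Si](C)(C)OC(=O)[C@H](CCCCC/C=C(/OC)O[Si](C)(C)C)[C@H](/C=C/C)/C=C/[C@H](CCCCC)O[Si](C)(C)C(C)(C)C
F9 | step 4 | (S)-4-iodobut-3-yn-2-ol | C[C@H](O)C#CI
F10 | step 4 | (S,Z)-4-iodobut-3-en-2-ol | C[C@H](O)/C=C\I
F11 | step 4 | (S,E)-tert-butyldimethyl[[1-(4,4,5,5-tetramethyl-1,3,2-dioxaborolan-2-yl)oct-1-en-3-yl]oxy]silane | CCCCC[C@H](O[Si](C)(C)C(C)(C)C)/C=C/B1OC(C)(C)C(C)(C)O1
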